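**Plan**

- Retrosynthesis: after acetate and redox adjustment, cut the cyclopropane bonds C8–C9 and C8–C10 (diazoalkane from the C7–C8 arm onto the C9=C10 enone), then C3=C4 of ring A (ring-closing metathesis), then C1–C6 with a ketone carbon C12 put back between them (photodecarbonylation of a cyclohex-4-ene-1,3-dione), then C5–C6 (Claisen) and C1–C2 (Birch alkylation) back to a salicylate.
- Forward: arene → six-membered dienone → 2,2,6,6-tetrasubstituted enedione → five-membered ring C1–C6–C11–C10–C9 by loss of CO → ring A → cyclopropane (cage) → oxygenation of ring A, adjustment of C11 and C15.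
- Enabling feature: C1 and C6 are the vicinal quaternary carbons shared by ring A and the five-membered ring. C1 is allylic to C9=C10 and α to the C15 carboxyl carbon, C6 is α to the C11 carbonyl, so a ketone carbon bridging them can leave as CO from a doubly stabilised radical pair.
- Stereochemistry: C1 from a prolinol-ether auxiliary in the Birch alkylation; C6 from C1 in the Claisen step; both carried through the crystal-phase photodecarbonylation; C8, C9, C10 from the α-face tether; C4 by ketol equilibration, C3 by equatorial hydride attack, C11 by acetate capture of a cyclopropylcarbinyl cation on its open face.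

Key step: step 9

**Remarks**

- Locants follow the target: C1 quaternary (bears C15H2OAc), C2–C5 rest of ring A (C3 OAc, C4 OH, C5 CMe2), C6 apex, C7 CH2, C8/C9/C10 cyclopropane (C10 methyl), C11 CHOAc. C12 is the extra ring carbonyl carbon that leaves as CO.
- α is the face of the ring C1–C6–C11–C10–C9 that carries C15, C7 and C8; β is the face that carries C2 and C5. On ring A, 3α is axial and 4α equatorial.
- Assumption: the auxiliary enantiomer is taken to be the one that directs allylation of the C1 enolate to the face drawn for 10.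

**Route**

Step 1
Reactants: 1 methyl 2-hydroxy-5-methylbenzoate; 2 allyl bromide
Product: 3 methyl 2-(allyloxy)-5-methylbenzoate
Conditions: K2CO3, acetone, reflux
Reagents that add atoms: none
Why: Williamson O-allylation of the phenol under carbonate conditions; no stereocentre is involved.

Step 2
Reactants: 3 methyl 2-(allyloxy)-5-methylbenzoate
Product: 4 methyl 3-allyl-2-hydroxy-5-methylbenzoate
Conditions: neat, 200 °C, Ar, sealed tube
Reagents that add atoms: none
Why: Aromatic Claisen rearrangement can end only at the one free ortho position because the para position carries the methyl group; the allyl group placed here becomes the C7–C8 arm.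

Step 3
Reactants: 4 methyl 3-allyl-2-hydroxy-5-methylbenzoate
Product: 5 methyl 3-allyl-2-methoxy-5-methylbenzoate
Conditions: MeI, K2CO3, DMF, 50 °C
Reagents that add atoms: iodomethane, CI
Why: Williamson methylation gives the 2-methoxy group that directs the dissolving-metal step and becomes the latent C12 oxygen.

Step 4
Reactants: 5 methyl 3-allyl-2-methoxy-5-methylbenzoate; 6 2-(methoxymethyl)pyrrolidine (the antipode giving 10 in step 6)
Product: 7 3-allyl-2-methoxy-5-methylbenzoyl 2-(methoxymethyl)pyrrolidine
Conditions: AlMe3 (2 equiv), PhMe, 0 → 90 °C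
Reagents that add atoms: none
Why: AlMe3-mediated aminolysis of the methyl ester by the secondary amine attaches the chiral auxiliary as a tertiary amide.

Step 5
Reactants: 7 3-allyl-2-methoxy-5-methylbenzoyl 2-(methoxymethyl)pyrrolidine
Product: 9 dioxolane-protected benzamide, via arylacetaldehyde 8 (not isolated)
Conditions: O3, CH2Cl2–MeOH, −78 °C; Me2S; then HOCH2CH2OH, TsOH (cat.), PhH, reflux (−H2O)
Reagents that add atoms: ethane-1,2-diol, OCCO
Why: Ozonolysis of the terminal alkene is far faster than attack on the arene, and the sensitive arylacetaldehyde is acetalised at once, so the arm survives the reducing, oxidising and basic steps that follow.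

Step 6
Reactants: 9 dioxolane-protected benzamide; 2 allyl bromide
Product: 10 1-allyl-2-methoxycyclohexa-2,5-diene-1-carboxamide
Conditions: K, NH3(l)–THF, t-BuOH (1 equiv), −78 °C; then allyl bromide, −78 °C
Reagents that add atoms: none
Why: Birch reductive alkylation: reduction with protonation para to the carboxamide leaves the amide enolate at C1, which is allylated on the face left open by the potassium-chelated methoxymethylpyrrolidine, so the auxiliary sets C1.

Step 7
Reactants: 10 1-allyl-2-methoxycyclohexa-2,5-diene-1-carboxamide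
Product: 11 cross-conjugated dienone (vinylogous methyl ester)
Conditions: (C5H5NH)2Cr2O7, t-BuOOH, Celite, PhH, rt
Reagents that add atoms: tert-butyl hydroperoxide, CC(C)(C)OO
Why: Allylic oxidation occurs at C11, the only doubly allylic methylene (between the enol ether and the C9=C10 alkene), and gives the 2,5-cyclohexadienone.

Step 8
Reactants: 11 cross-conjugated dienone (vinylogous methyl ester); 12 3-methylbut-2-en-1-ol
Product: 14 enedione with quaternary C1 and C6, via prenyl vinylogous ester 13 (not isolated)
Conditions: 3-methylbut-2-en-1-ol (5 equiv), PPTS (cat.), PhH, 4 Å MS, 60 °C; then Et3N (cat.), PhMe, 110 °C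
Reagents that add atoms: none
Why: Acid-catalysed alkoxy exchange at the vinylogous ester carbon C12 and Claisen rearrangement of the resulting allyl vinyl ether deliver the 1,1-dimethylallyl group to C6 through a chair transition state on the β-face, anti to the bulky N-acylpyrrolidine on C1, so C6 is set by C1 with allyl and 1,1-dimethylallyl cis.

Step 9
Reactants: 14 enedione with quaternary C1 and C6
Product: 15 cyclopentenone with vicinal quaternary C1 and C6
Conditions: hν (λ > 300 nm, medium-pressure Hg lamp, Pyrex), crystalline 14 as a stirred aqueous suspension (sodium dodecyl sulfate), 10–20 °C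
Reagents that add atoms: none
Why: Proposed new method: n,π* excitation of the saturated C12 ketone leads to α-cleavage (Norrish type 1) to an acyl–alkyl biradical, the acyl radical loses CO because both carbons are stabilised (C1 allylic to C9=C10 and α to the C15 amide, C6 α to the C11 ketone), and the 1,5-biradical collapses to the C1–C6 bond; the closest known reaction type is the solid-state photodecarbonylation of crystalline ketones that carry radical-stabilising groups on both α-carbons and give vicinal quaternary centres. The five-membered ring closes by radical–radical combination of the two ends of the chain C1–C9=C10–C11–C6, a contraction of the six-membered enedione. C1 and C6 are not created here but carried over: in the lattice the two trigonal centres cannot rotate, each should rebond on the lobe vacated by C12, and both configurations should be retained. The step needs bonding at C1 and not at C10, the other end of the delocalised radical; bonding at C10 would give a strained vinylcyclopropanone that reopens, so the cyclopentenone is the sink. It also needs decarbonylation to outrun re-closure and 1,3-acyl shift, which the double stabilisation of the radical pair and the rigid crystal are expected to provide.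

Step 10
Reactants: 15 cyclopentenone with vicinal quaternary C1 and C6
Product: 16 cis-fused hydrindenone (ring A closed)
Conditions: second-generation Grubbs catalyst RuCl2(=CHPh)(H2IMes)(PCy3) (5 mol %), CH2Cl2, 40 °C
Reagents that add atoms: none
Why: Ring-closing metathesis between the allyl group on C1 and the vinyl group of the 1,1-dimethylallyl unit on C6, which are cis, closes ring A as a cyclohexene; the electron-poor trisubstituted enone alkene does not take part.

Step 11
Reactants: 16 cis-fused hydrindenone (ring A closed)
Product: 18 aldehyde tosylhydrazone, via aldehyde 17 (not isolated)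
Conditions: 1 M HCl, THF, rt; then TsNHNH2, MeOH, rt
Reagents that add atoms: 4-methylbenzenesulfonohydrazide, Cc1ccc(cc1)S(=O)(=O)NN
Why: Acetal hydrolysis followed by condensation at the unhindered aldehyde; the C11 ketone is conjugated and flanked by a quaternary carbon and does not condense.

Step 12
Reactants: 18 aldehyde tosylhydrazone
Product: 21 cage ketone (cyclopropane closed), via diazoalkane 19 (not isolated), via bridged pyrazoline 20 (not isolated)
Conditions: NaH, THF, 0 °C; then PhMe, 90 °C; then hν (350 nm), rt
Reagents that add atoms: none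
Why: Bamford–Stevens formation of the diazoalkane, intramolecular 1,3-dipolar cycloaddition to the enone (diazo carbon to the β-carbon C9, nitrogen to C10) and loss of N2 from the 1-pyrazoline close the cyclopropane; the α-face tether through C7 fixes C8, C9 and C10.

Step 13
Reactants: 21 cage ketone (cyclopropane closed)
Product: 23 3-oxo-4α-hydroxy ketol, via kinetic ketol 22 (not isolated)
Conditions: RuCl3·xH2O (1 mol %), 2KHSO5·KHSO4·K2SO4, NaHCO3, EtOAc–MeCN–H2O, 0 °C; then K2CO3 (0.2 equiv), degassed MeOH, rt
Reagents that add atoms: potassium peroxymonosulfate, [K+].OOS([O-])(=O)=O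
Why: Ruthenium tetroxide-catalysed ketohydroxylation of the only alkene, then base equilibration through the enediol (the regioisomeric ketol converges as well) to the more stable α-ketol, which by analogy with 2,3-dioxygenated 4,4-dimethyl ring-A terpenoids has the carbonyl at C3 away from the gem-dimethyl carbon and the C4 hydroxyl equatorial (α), so C4 is set under thermodynamic control.

Step 14
Reactants: 23 3-oxo-4α-hydroxy ketol
Product: 25 3α,4α,11β,15-tetraol, via diol ketone 24 (not isolated)
Conditions: LiBH(s-Bu)3, THF, −78 °C; then LiH2N·BH3 (from H3N·BH3 and LiN(i-Pr)2), THF, 0 °C → rt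
Reagents that add atoms: none
Why: The bulky borohydride attacks the C3 ketone equatorially (axial approach is blocked by the axial C15 substituent and the axial C5 methyl) to give the axial 3α-alcohol, then the amidoborohydride reduces the tertiary amide to the primary alcohol and the C11 ketone from its open C7 side, which gives the 11β-alcohol that is inverted in step 16.

Step 15
Reactants: 25 3α,4α,11β,15-tetraol
Product: 27 15-acetate 3,4-orthoacetate, via 15-monoacetate 26 (not isolated)
Conditions: Ac2O (1.1 equiv), pyridine, CH2Cl2, −20 °C; then MeC(OMe)3, PPTS (cat.), CH2Cl2, rt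
Reagents that add atoms: acetic anhydride, CC(=O)OC(C)=O; trimethyl orthoacetate, COC(C)(OC)OC
Why: Acylation of the primary alcohol is much faster than that of the three hindered secondary alcohols, and the cis-3,4-diol then forms the five-membered cyclic orthoester by acid-catalysed exchange.

Step 16
Reactants: 27 15-acetate 3,4-orthoacetate
Product: 30 CNP0197219.1, via 11β-mesylate 28 (not isolated), via 11α-acetoxy orthoacetate 29 (not isolated)
Conditions: (MeSO2)2O, Et3N, CH2Cl2, −30 °C; then KOAc, AcOH, rt → 40 °C; then H2O (AcOH–H2O 4:1), rt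
Reagents that add atoms: acetic acid, CC(O)=O; water, O
Why: The strained, ring-A-facing 11β-mesylate ionises to the bisected cyclopropylcarbinyl (nortricyclyl-type) cation, which acetate captures at C11 from the open C7 face (SN1 solvolysis with net inversion), and aqueous acid then opens the orthoester through the dioxolanylium ion to the axial 3α-acetate and the equatorial 4α-alcohol.

**Compound list**

1 | methyl 2-hydroxy-5-methylbenzoate | COC(=O)c1cc(C)ccc1O | starting material
2 | allyl bromide (3-bromoprop-1-ene) | C=CCBr | starting material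
3 | methyl 5-methyl-2-(prop-2-enyloxy)benzoate | COC(=O)c1cc(C)ccc1OCC=C | intermediate
4 | methyl 2-hydroxy-5-methyl-3-(prop-2-enyl)benzoate | COC(=O)c1cc(C)cc(CC=C)c1O | intermediate
5 | methyl 2-methoxy-5-methyl-3-(prop-2-enyl)benzoate | COC(=O)c1cc(C)cc(CC=C)c1OC | intermediate
6 | 2-(methoxymethyl)pyrrolidine (one enantiomer; the auxiliary is drawn without its configuration here and in all its amides) | COCC1CCCN1 | starting material
7 | [2-(methoxymethyl)pyrrolidin-1-yl][2-methoxy-5-methyl-3-(prop-2-enyl)phenyl]methanone | COCC1CCCN1C(=O)c1cc(C)cc(CC=C)c1OC | intermediate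
8 | 2-{2-methoxy-3-[2-(methoxymethyl)pyrrolidine-1-carbonyl]-5-methylphenyl}acetaldehyde | COCC1CCCN1C(=O)c1cc(C)cc(CC=O)c1OC | intermediate (not isolated)
9 | [3-(1,3-dioxolan-2-ylmethyl)-2-methoxy-5-methylphenyl][2-(methoxymethyl)pyrrolidin-1-yl]methanone | COCC1CCCN1C(=O)c1cc(C)cc(CC2OCCO2)c1OC | intermediate
10 | [3-(1,3-dioxolan-2-ylmethyl)-2-methoxy-5-methyl-1-(prop-2-enyl)cyclohexa-2,5-dien-1-yl][2-(methoxymethyl)pyrrolidin-1-yl]methanone; quaternary ring carbon (target C1) as in the SMILES | COCC1CCCN1C(=O)[C@@]1(CC=C)C=C(C)CC(CC2OCCO2)=C1OC | intermediate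
11 | 2-(1,3-dioxolan-2-ylmethyl)-3-methoxy-6-methyl-4-(prop-2-enyl)-4-[2-(methoxymethyl)pyrrolidine-1-carbonyl]cyclohexa-2,5-dien-1-one (C4 of this name is target C1) | COCC1CCCN1C(=O)[C@@]1(CC=C)C=C(C)C(=O)C(CC2OCCO2)=C1OC | intermediate
12 | 3-methylbut-2-en-1-ol (prenyl alcohol) | CC(C)=CCO | starting material
13 | 3-(3-methylbut-2-enyloxy) analogue of 11 (prenyl vinylogous ester at C12) | COCC1CCCN1C(=O)[C@@]1(CC=C)C=C(C)C(=O)C(CC2OCCO2)=C1OCC=C(C)C | intermediate (not isolated)
14 | 2-(1,3-dioxolan-2-ylmethyl)-4-methyl-2-(2-methylbut-3-en-2-yl)-6-(prop-2-enyl)-6-[2-(methoxymethyl)pyrrolidine-1-carbonyl]cyclohex-4-ene-1,3-dione; prop-2-enyl (on target C1) and 2-methylbut-3-en-2-yl (on target C6) cis, carboxamide and dioxolanylmethyl cis | COCC1CCCN1C(=O)[C@@]1(CC=C)C=C(C)C(=O)[C@](CC2OCCO2)(C(C)(C)C=C)C1=O | intermediate (precursor of the key step)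
15 | 5-(1,3-dioxolan-2-ylmethyl)-2-methyl-5-(2-methylbut-3-en-2-yl)-4-(prop-2-enyl)-4-[2-(methoxymethyl)pyrrolidine-1-carbonyl]cyclopent-2-en-1-one; prop-2-enyl and 2-methylbut-3-en-2-yl cis (β), carboxamide and dioxolanylmethyl cis (α) | COCC1CCCN1C(=O)[C@@]1(CC=C)C=C(C)C(=O)[C@]1(CC2OCCO2)C(C)(C)C=C | intermediate (product of the key step)
16 | cis-fused 7a-(1,3-dioxolan-2-ylmethyl)-2,7,7-trimethyl-3a-[2-(methoxymethyl)pyrrolidine-1-carbonyl]-3a,4,7,7a-tetrahydro-1H-inden-1-one (ring A C1–C2–C3=C4–C5–C6; both angular groups α) | COCC1CCCN1C(=O)[C@]12CC=CC(C)(C)[C@@]1(CC3OCCO3)C(=O)C(C)=C2 | intermediate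
17 | aldehyde from 16 (C6–CH2–CHO arm) | COCC1CCCN1C(=O)[C@]12CC=CC(C)(C)[C@@]1(CC=O)C(=O)C(C)=C2 | intermediate (not isolated)
18 | (E)-4-methylbenzenesulfonylhydrazone of 17 | COCC1CCCN1C(=O)[C@]12CC=CC(C)(C)[C@@]1(C/C=N/NS(=O)(=O)c3ccc(C)cc3)C(=O)C(C)=C2 | intermediate
19 | diazoalkane from 18 (C6–CH2–CH=N2) | COCC1CCCN1C(=O)[C@]12CC=CC(C)(C)[C@@]1(CC=[N+]=[N-])C(=O)C(C)=C2 | intermediate (not isolated)
20 | bridged 1-pyrazoline (C8–C9 bond formed, N=N spanning C8 and C10 on the α-face, C10 methyl β) | COCC1CCCN1C(=O)[C@]12CC=CC(C)(C)[C@@]1(C[C@H]3N=N[C@]4(C)[C@@H]23)C4=O | intermediate (not isolated)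
21 | cage ketone: target skeleton with C11 ketone, ring A alkene C3=C4 and the C15 carboxamide | COCC1CCCN1C(=O)[C@]12CC=CC(C)(C)[C@]13C[C@@H]1[C@H]2[C@]1(C)C3=O | intermediate
22 | 3-oxo-4β-hydroxy (axial OH) ketol of the cage, C11 ketone, C15 carboxamide | COCC1CCCN1C(=O)[C@]12CC(=O)[C@@H](O)C(C)(C)[C@]13C[C@@H]1[C@H]2[C@]1(C)C3=O | intermediate (not isolated)
23 | 3-oxo-4α-hydroxy (equatorial OH) ketol of the cage, C11 ketone, C15 carboxamide | COCC1CCCN1C(=O)[C@]12CC(=O)[C@H](O)C(C)(C)[C@]13C[C@@H]1[C@H]2[C@]1(C)C3=O | intermediate
24 | 3α,4α-diol of the cage with C11 ketone and C15 carboxamide | COCC1CCCN1C(=O)[C@]12C[C@H](O)[C@H](O)C(C)(C)[C@]13C[C@@H]1[C@H]2[C@]1(C)C3=O | intermediate (not isolated)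
25 | 3α,4α,11β,15-tetraol of the cage (C11 epimer of the natural tetraol) | OC[C@]12C[C@H](O)[C@H](O)C(C)(C)[C@]13C[C@@H]1[C@H]2[C@]1(C)[C@@H]3O | intermediate
26 | 15-O-acetyl-3α,4α,11β-triol | CC(=O)OC[C@]12C[C@H](O)[C@H](O)C(C)(C)[C@]13C[C@@H]1[C@H]2[C@]1(C)[C@@H]3O | intermediate (not isolated)
27 | 15-O-acetyl-3α,4α-O-(1-methoxyethylidene)-11β-ol (orthoester carbon as a mixture) | CC(=O)OC[C@]12C[C@@H]4OC(C)(OC)O[C@@H]4C(C)(C)[C@]13C[C@@H]1[C@H]2[C@]1(C)[C@@H]3O | intermediate
28 | 11β-methanesulfonate of 27 | CC(=O)OC[C@]12C[C@@H]4OC(C)(OC)O[C@@H]4C(C)(C)[C@]13C[C@@H]1[C@H]2[C@]1(C)[C@@H]3OS(C)(=O)=O | intermediate (not isolated)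
29 | 11α,15-di-O-acetyl-3α,4α-O-(1-methoxyethylidene) compound | CC(=O)OC[C@]12C[C@@H]4OC(C)(OC)O[C@@H]4C(C)(C)[C@]13C[C@@H]1[C@H]2[C@]1(C)[C@H]3OC(C)=O | intermediate (not isolated)
30 | CNP0197219.1 (3α,11α,15-triacetoxy-4α-hydroxy cage) | CC(=O)OC[C@]12C[C@H](OC(C)=O)[C@H](O)C(C)(C)[C@]13C[C@@H]1[C@H]2[C@]1(C)[C@H]3OC(C)=O | target

**Count and risks**

Total steps: 16. Longest linear sequence: 16 steps (from 1; all other inputs are commercial).

Steps most likely to fail:

1. Step 9 (photodecarbonylation). The excited ketone may re-close after α-cleavage or divert to a 1,3-acyl shift, and the radical pair may lose its configuration if 14 does not crystallise or the lattice softens during irradiation.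

2. Step 8 (exchange and Claisen rearrangement). Ionisation of the prenyl ether may outrun the [3,3] shift and transfer a linear prenyl group, or the shift may not discriminate the two faces of C6 well enough. Fallback (sets out from 11, returns at 14): O-demethylation with NaSEt in DMF gives the free vinylogous acid F1. Iridium-catalysed reverse prenylation ([Ir(cod)Cl]2, a chiral phosphoramidite ligand, tert-butyl 2-methylbut-3-en-2-yl carbonate, THF) then forms the C6–C5 bond at the tertiary allyl terminus with the ligand enantiomer chosen to reinforce attack anti to the amide, and gives 14 without an O-allyl intermediate.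

3. Step 16 (inversion at C11). The cyclopropylcarbinyl cation may be captured at C8 or C9 with opening of the three-membered ring, or sulfonylation of the buried hydroxyl may stall. Fallback (sets out from 21, returns at 29; no cation is involved):
   - OsO4 with N-methylmorpholine N-oxide is expected to dihydroxylate ring A on its β-face, anti to the axial C15 amide and the axial C5 methyl, to the 3β,4β-diol F2, whose axial C4 hydroxyl lies 1,3-diaxial to C11.
   - Me4NBH(OAc)3 (AcOH–MeCN, −20 °C, Evans–Saksena-type directed reduction) delivers hydride to C11 from the ring-A side and gives the 11α-alcohol F3.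
   - Oxidation of the equatorial C3 carbinol (TEMPO cat., PhI(OAc)2) gives the 3-oxo-4β-hydroxy ketol F4, and K2CO3 in MeOH epimerises C4 to the 4α-ketol F5.
   - LiBH(s-Bu)3 then LiH2N·BH3 give the 3α,4α,11α,15-tetraol F6.
   - Orthoacetate formation (MeC(OMe)3, PPTS) followed by acetylation of both free hydroxyls (Ac2O, DMAP, pyridine) gives 29, which aqueous acetic acid opens to 30 as in step 16.

**Further compounds**

F1 | step 8 | free vinylogous acid from 11 (3-hydroxy-2,5-cyclohexadienone tautomer) | COCC1CCCN1C(=O)[C@@]1(CC=C)C=C(C)C(=O)C(CC2OCCO2)=C1O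
F2 | step 16 | 3β,4β-diol of cage ketone 21 | COCC1CCCN1C(=O)[C@]12C[C@@H](O)[C@@H](O)C(C)(C)[C@]13C[C@@H]1[C@H]2[C@]1(C)C3=O
F3 | step 16 | 3β,4β,11α-triol with C15 carboxamide | COCC1CCCN1C(=O)[C@]12C[C@@H](O)[C@@H](O)C(C)(C)[C@]13C[C@@H]1[C@H]2[C@]1(C)[C@H]3O
F4 | step 16 | 3-oxo-4β,11α-diol with C15 carboxamide | COCC1CCCN1C(=O)[C@]12CC(=O)[C@@H](O)C(C)(C)[C@]13C[C@@H]1[C@H]2[C@]1(C)[C@H]3O
F5 | step 16 | 3-oxo-4α,11α-diol with C15 carboxamide | COCC1CCCN1C(=O)[C@]12CC(=O)[C@H](O)C(C)(C)[C@]13C[C@@H]1[C@H]2[C@]1(C)[C@H]3O
F6 | step 16 | 3α,4α,11α,15-tetraol | OC[C@]12C[C@H](O)[C@H](O)C(C)(C)[C@]13C[C@@H]1[C@H]2[C@]1(C)[C@H]3O
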